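A direct plan would make ring B arylacetic acid A2 by copper-catalysed hydroxylation of the symmetric dibromide A1, condense it with ring A aldehyde A3 (Perkin) to the triacetoxy acrylic acid A4, hydrogenate to the racemic acid A5, convert A5 into ketene A6 and add methanol under a chiral squaramide, then remove the acetates.
Its weakest steps would be:
- The mono-hydroxylation of A1 to A2: one of two equivalent C–Br bonds must react and the other must not, so the step is a statistical desymmetrisation held only by stoichiometry.
- The hydrogenation of A4 to A5 followed by dehydrochlorination to A6: the stereocentre is made racemic and then flattened again, so reduction, chloride formation and ketene formation build no bond of the target.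
- The enantioselective methanolysis of A6: the only stereocentre would rest on a reaction without precedent for ketenes, with unknown sense and level of induction, at the end of the route.

**Retrosynthetic overview**
- The target is cut at the bond between the stereogenic α-carbon C2 and C1 of ring B (the 3-bromo-5-hydroxy-4-methoxyphenyl ring). A cobalt–bisoxazoline enantioconvergent Negishi arylation joins racemic α-bromo ester 6 (ring A) with arylzinc 12 (ring B) and sets C2 in the same operation.
- C2 invites this because it is a tertiary α-aryl ester carbon flanked by CO2R, CH2Ar and H, so both enantiomers of an easily made bromide pass through one planar α-ester radical.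
- Ring A bromo ester 6 comes from 5,6-dibromovanillin by demethylation, MOM protection, Wittig olefination and 1,4-hydrosilylation/bromination. Ring B comes from 3-bromo-2-methoxyphenol by C–H borylation/iodination at the one unhindered C–H para to OMe, so no dibromide is desymmetrised.
- No ring is formed; both arenes are bought with their O/Br pattern. The stereocentre is set once by a precedented catalyst class, and the last step only removes MOM and exchanges benzyl for methyl.

Key step: step 7

Assumption: 5,6-dibromovanillin (1) and 3-bromo-2-methoxyphenol (7) are taken as catalogue compounds. The (R,R) ligand antipode in step 7 is assumed to give the (R)-ester by analogy with simple 2-bromoalkanoates; this must be verified on an analytical run, and the other antipode is equally available.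

**Step 1**
Reactants: 1 2,3-dibromo-4-hydroxy-5-methoxybenzaldehyde (5,6-dibromovanillin)
Product: 2 2,3-dibromo-4,5-dihydroxybenzaldehyde
Conditions: BBr3 (3 equiv), CH2Cl2, −78 °C to rt; then H2O
Reagents that add atoms: none
Why: Lewis-acid cleavage of the aryl methyl ether (BBr3 demethylation), assisted by the neighbouring phenol through a cyclic borate; the aldehyde and the aryl bromides are inert and no stereocentre is involved.

**Step 2**
Reactants: 2 2,3-dibromo-4,5-dihydroxybenzaldehyde
Product: 3 2,3-dibromo-4,5-bis(methoxymethoxy)benzaldehyde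
Conditions: MOMCl (3 equiv), iPr2NEt (4 equiv), CH2Cl2, 0 °C to rt
Reagents that add atoms: chloromethyl methyl ether, COCCl
Why: O-alkylation of both phenols (MOM protection) gives acetal ethers that should survive ylide, silane, organomagnesium and organozinc chemistry and fall off in the final acidic methanol; no stereocentre.

**Step 3**
Reactants: 3 2,3-dibromo-4,5-bis(methoxymethoxy)benzaldehyde
Product: 4 benzyl (2E)-3-[2,3-dibromo-4,5-bis(methoxymethoxy)phenyl]prop-2-enoate
Conditions: Ph3P=CHCO2Bn (1.2 equiv), toluene, 80 °C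
Reagents that add atoms: benzyl (triphenylphosphoranylidene)acetate, O=C(OCc1ccccc1)C=P(c1ccccc1)(c1ccccc1)c1ccccc1
Why: Wittig olefination with a stabilised ylide should give the (E)-cinnamate; the benzyl ester is chosen because, to the best of recollection, the enantioconvergent coupling of step 7 is best documented for benzyl 2-bromoalkanoates; no stereocentre.

**Step 4**
Reactants: 4 benzyl (2E)-3-[2,3-dibromo-4,5-bis(methoxymethoxy)phenyl]prop-2-enoate
Product: 6 benzyl rac-2-bromo-3-[2,3-dibromo-4,5-bis(methoxymethoxy)phenyl]propanoate, via silyl ketene acetal 5 (not isolated)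
Conditions: RhCl(PPh3)3 (1 mol %), Et3SiH (1.2 equiv), toluene, 60 °C; evaporate; NBS (1.1 equiv), THF, −78 °C
Reagents that add atoms: N-bromosuccinimide, O=C1CCC(=O)N1Br
Why: Rhodium-catalysed 1,4-hydrosilylation of the enoate gives the silyl ketene acetal, which NBS brominates at carbon (α-halogenation of a silyl ketene acetal) far faster than the hindered arene; aryl C–Br, MOM and benzyl ester are untouched, and the new centre is left racemic on purpose because step 7 is stereoconvergent.

**Step 5**
Reactants: 7 3-bromo-2-methoxyphenol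
Product: 8 1-bromo-2-methoxy-3-(methoxymethoxy)benzene
Conditions: MOMCl (1.5 equiv), iPr2NEt (2 equiv), CH2Cl2, 0 °C to rt
Reagents that add atoms: chloromethyl methyl ether, COCCl
Why: O-alkylation of the phenol (MOM protection) masks the acidic O–H before C–H borylation and organometallic formation; no stereocentre.

**Step 6**
Reactants: 8 1-bromo-2-methoxy-3-(methoxymethoxy)benzene
Product: 10 1-bromo-5-iodo-2-methoxy-3-(methoxymethoxy)benzene, via aryl pinacol boronate 9 (not isolated)
Conditions: [Ir(OMe)(cod)]2 (1.5 mol %), 4,4′-di-tert-butyl-2,2′-bipyridine (3 mol %), B2pin2 (1.0 equiv), THF, 80 °C; evaporate; CuI (10 mol %), 1,10-phenanthroline (20 mol %), KI (1.5 equiv), MeOH/H2O 4:1, air, 80 °C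
Reagents that add atoms: potassium iodide, [K+].[I-]
Why: Sterically controlled iridium-catalysed C–H borylation takes the only C–H bond without an ortho substituent (C5, para to OMe), and copper-catalysed aerobic iododeboronation converts the boronate into the iodide in the same flask; the aryl C–Br bond and the MOM ether are inert and no stereocentre is involved.

**Step 7**
Reactants: 10 1-bromo-5-iodo-2-methoxy-3-(methoxymethoxy)benzene; 6 benzyl rac-2-bromo-3-[2,3-dibromo-4,5-bis(methoxymethoxy)phenyl]propanoate
Product: 13 benzyl (2R)-2-[3-bromo-4-methoxy-5-(methoxymethoxy)phenyl]-3-[2,3-dibromo-4,5-bis(methoxymethoxy)phenyl]propanoate, via arylmagnesium chloride 11 (not isolated), via arylzinc bromide 12 (not isolated)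
Conditions: 10 (1.4 equiv), iPrMgCl·LiCl (1.4 equiv), THF, −20 °C; ZnBr2 (1.5 equiv), to rt; evaporate, redissolve in THF; then 6 (1.0 equiv), CoI2 (10 mol %), 2,2′-(1,3-diphenylpropane-2,2-diyl)bis[(4R)-4-phenyl-4,5-dihydrooxazole] (12 mol %), THF, −25 °C
Reagents that add atoms: none
Why: Arylzinc 12 converts the CoI2–bisoxazoline complex into a low-valent aryl cobalt species that abstracts bromine from either enantiomer of 6 to give one planar α-(benzyloxycarbonyl)alkyl radical, which is captured at the chiral aryl cobalt centre and reductively eliminated to form the C2–C1(ring B) bond. The closest known reaction type is the cobalt–bisoxazoline-catalysed enantioconvergent Negishi (and Kumada) arylation of racemic benzyl 2-bromoalkanoates with arylzinc halides, recalled as tolerating aryl halides, acetals and esters; no ring is closed. The single new stereocentre C2 is controlled by the ligand in the radical-capture and reductive-elimination events, so the racemate is funnelled into one configuration; the CIP order (CO2R > aryl > CH2Ar > H) is the same as in simple 2-arylalkanoates, which is the basis of the ligand choice. The step needs chemoselectivity for the C(sp3)–Br bond over three aryl C–Br bonds, and this is secured because the α-carbonyl C–Br bond is much the weakest and is broken by atom abstraction at −25 °C, whereas electron-rich aryl bromides would need an oxidative addition that this catalyst should not perform at that temperature. In forming 12, iodine–magnesium exchange at −20 °C is selective for C–I over C–Br, the metal sits meta to bromine so no aryne can form, and C2 and C6 of ring B carry hydrogen so transmetallation is unhindered. The 2-iodopropane from the exchange is removed by evaporation at the arylzinc stage so that it cannot compete as an alkyl electrophile, and the non-basic arylzinc should leave the enolisable product configurationally intact.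

**Step 8**
Reactants: 13 benzyl (2R)-2-[3-bromo-4-methoxy-5-(methoxymethoxy)phenyl]-3-[2,3-dibromo-4,5-bis(methoxymethoxy)phenyl]propanoate
Product: 14 methyl (2R)-2-(3-bromo-5-hydroxy-4-methoxyphenyl)-3-(2,3-dibromo-4,5-dihydroxyphenyl)propanoate
Conditions: HCl (1.25 M in MeOH, large excess), 50 °C
Reagents that add atoms: methanol, CO
Why: Acid-catalysed acetal cleavage of the three MOM ethers together with acid-catalysed transesterification (Fischer-type acyl exchange) of the benzyl into the methyl ester, driven by the excess of methanol; the α-aryl stereocentre does not enolise appreciably under acid and should be kept.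

**Compound list**
1 | 2,3-dibromo-4-hydroxy-5-methoxybenzaldehyde (5,6-dibromovanillin) | O=Cc1cc(OC)c(O)c(Br)c1Br | starting material
2 | 2,3-dibromo-4,5-dihydroxybenzaldehyde | O=Cc1cc(O)c(O)c(Br)c1Br | intermediate
3 | 2,3-dibromo-4,5-bis(methoxymethoxy)benzaldehyde | O=Cc1cc(OCOC)c(OCOC)c(Br)c1Br | intermediate
4 | benzyl (2E)-3-[2,3-dibromo-4,5-bis(methoxymethoxy)phenyl]prop-2-enoate | O=C(OCc1ccccc1)/C=C/c1cc(OCOC)c(OCOC)c(Br)c1Br | intermediate
5 | benzyl triethylsilyl ketene acetal of 3-[2,3-dibromo-4,5-bis(methoxymethoxy)phenyl]propanoic acid (E/Z mixture) | CC[Si](CC)(CC)OC(OCc1ccccc1)=CCc1cc(OCOC)c(OCOC)c(Br)c1Br | intermediate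
6 | benzyl rac-2-bromo-3-[2,3-dibromo-4,5-bis(methoxymethoxy)phenyl]propanoate | O=C(OCc1ccccc1)C(Br)Cc1cc(OCOC)c(OCOC)c(Br)c1Br | intermediate
7 | 3-bromo-2-methoxyphenol | COc1c(O)cccc1Br | starting material
8 | 1-bromo-2-methoxy-3-(methoxymethoxy)benzene | COCOc1cccc(Br)c1OC | intermediate
9 | 2-[3-bromo-4-methoxy-5-(methoxymethoxy)phenyl]-4,4,5,5-tetramethyl-1,3,2-dioxaborolane | COCOc1cc(B2OC(C)(C)C(C)(C)O2)cc(Br)c1OC | intermediate
10 | 1-bromo-5-iodo-2-methoxy-3-(methoxymethoxy)benzene | COCOc1cc(I)cc(Br)c1OC | intermediate
11 | [3-bromo-4-methoxy-5-(methoxymethoxy)phenyl]magnesium chloride (LiCl complex) | COCOc1cc([Mg]Cl)cc(Br)c1OC | intermediate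
12 | [3-bromo-4-methoxy-5-(methoxymethoxy)phenyl]zinc bromide | COCOc1cc([Zn]Br)cc(Br)c1OC | intermediate
13 | benzyl (2R)-2-[3-bromo-4-methoxy-5-(methoxymethoxy)phenyl]-3-[2,3-dibromo-4,5-bis(methoxymethoxy)phenyl]propanoate | O=C(OCc1ccccc1)[C@H](Cc1cc(OCOC)c(OCOC)c(Br)c1Br)c1cc(OCOC)c(OC)c(Br)c1 | intermediate
14 | methyl (2R)-2-(3-bromo-5-hydroxy-4-methoxyphenyl)-3-(2,3-dibromo-4,5-dihydroxyphenyl)propanoate | COC(=O)[C@H](Cc1cc(O)c(O)c(Br)c1Br)c1cc(O)c(OC)c(Br)c1 | target

**Step count**
Total: 8 steps (ring A branch 4, ring B branch 2, union 1, final deprotection/ester exchange 1). Longest linear sequence: 6 steps (steps 1, 2, 3, 4, 7, 8).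

**Steps most likely to fail, with fallbacks**

Step 7. The planar radical may be captured outside the chiral pocket or by ligand-free cobalt, or the bulky 2-bromoaryl side chain may lower facial discrimination, so that enantiocontrol is insufficient. The fallback sets out from 6 and 12 and returns to the route at 14. The two fragments would be coupled without asymmetric induction (CoI2, TMEDA, THF, 0 °C) to benzyl rac-2-[3-bromo-4-methoxy-5-(methoxymethoxy)phenyl]-3-[2,3-dibromo-4,5-bis(methoxymethoxy)phenyl]propanoate F1. Saponification (LiOH, THF/H2O) would give rac-2-[3-bromo-4-methoxy-5-(methoxymethoxy)phenyl]-3-[2,3-dibromo-4,5-bis(methoxymethoxy)phenyl]propanoic acid F2. Neutral chlorination (1-chloro-N,N,2-trimethylprop-1-en-1-amine, CH2Cl2) would give the corresponding propanoyl chloride F3, and dehydrochlorination (Me2NEt, toluene, rt) the aryl alkyl ketene 2-[3-bromo-4-methoxy-5-(methoxymethoxy)phenyl]-3-[2,3-dibromo-4,5-bis(methoxymethoxy)phenyl]prop-1-en-1-one F4. Addition of (R)-pantolactone at −78 °C is the known, highly diastereoselective addition of α-hydroxy lactones to aryl alkyl ketenes, and it should give (3R)-4,4-dimethyl-2-oxooxolan-3-yl (2R)-2-[3-bromo-4-methoxy-5-(methoxymethoxy)phenyl]-3-[2,3-dibromo-4,5-bis(methoxymethoxy)phenyl]propanoate F5. LiOH/H2O2 at 0 °C would free (2R)-2-[3-bromo-4-methoxy-5-(methoxymethoxy)phenyl]-3-[2,3-dibromo-4,5-bis(methoxymethoxy)phenyl]propanoic acid F6. HCl in MeOH at rt (Fischer esterification with MOM cleavage) would then give 14.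

Step 4. 1,2-Hydrosilylation or C-silylation may compete with 1,4-addition, or the silyl ketene acetal may be protonated before it meets the bromine source, leaving saturated ester. The fallback sets out from 4 and returns at 6, with reduction and halogenation separated. Diimide (2-nitrobenzenesulfonohydrazide, Et3N, CH2Cl2, rt) would saturate the C=C bond to benzyl 3-[2,3-dibromo-4,5-bis(methoxymethoxy)phenyl]propanoate F7. Kinetic deprotonation with in situ silylation (LiN(SiMe3)2, Me3SiCl, THF, −78 °C) would give the benzyl trimethylsilyl ketene acetal of 3-[2,3-dibromo-4,5-bis(methoxymethoxy)phenyl]propanoic acid F8, and NBS at −78 °C would give 6.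

Step 8. Acyl exchange at the α-branched benzyl ester may be slow, so that the time and temperature needed leave mixed benzyl/methyl esters or begin to erode C2. The fallback sets out from 13 and returns at 14, cleaving at the alkyl–oxygen bonds instead of the acyl carbon. BCl3 with pentamethylbenzene in CH2Cl2 at −78 °C should remove the benzyl ester and the three MOM ethers while sparing the aryl methyl ether, giving (2R)-2-(3-bromo-5-hydroxy-4-methoxyphenyl)-3-(2,3-dibromo-4,5-dihydroxyphenyl)propanoic acid F9. HCl in MeOH at rt (Fischer esterification) would then give 14.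

**Further compounds**
F1 | step 7 | benzyl rac-2-[3-bromo-4-methoxy-5-(methoxymethoxy)phenyl]-3-[2,3-dibromo-4,5-bis(methoxymethoxy)phenyl]propanoate | O=C(OCc1ccccc1)C(Cc1cc(OCOC)c(OCOC)c(Br)c1Br)c1cc(OCOC)c(OC)c(Br)c1
F2 | step 7 | rac-2-[3-bromo-4-methoxy-5-(methoxymethoxy)phenyl]-3-[2,3-dibromo-4,5-bis(methoxymethoxy)phenyl]propanoic acid | OC(=O)C(Cc1cc(OCOC)c(OCOC)c(Br)c1Br)c1cc(OCOC)c(OC)c(Br)c1
F3 | step 7 | rac-2-[3-bromo-4-methoxy-5-(methoxymethoxy)phenyl]-3-[2,3-dibromo-4,5-bis(methoxymethoxy)phenyl]propanoyl chloride | ClC(=O)C(Cc1cc(OCOC)c(OCOC)c(Br)c1Br)c1cc(OCOC)c(OC)c(Br)c1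
F4 | step 7 | 2-[3-bromo-4-methoxy-5-(methoxymethoxy)phenyl]-3-[2,3-dibromo-4,5-bis(methoxymethoxy)phenyl]prop-1-en-1-one | O=C=C(Cc1cc(OCOC)c(OCOC)c(Br)c1Br)c1cc(OCOC)c(OC)c(Br)c1
F5 | step 7 | (3R)-4,4-dimethyl-2-oxooxolan-3-yl (2R)-2-[3-bromo-4-methoxy-5-(methoxymethoxy)phenyl]-3-[2,3-dibromo-4,5-bis(methoxymethoxy)phenyl]propanoate | CC1(C)COC(=O)[C@@H]1OC(=O)[C@H](Cc1cc(OCOC)c(OCOC)c(Br)c1Br)c1cc(OCOC)c(OC)c(Br)c1
F6 | step 7 | (2R)-2-[3-bromo-4-methoxy-5-(methoxymethoxy)phenyl]-3-[2,3-dibromo-4,5-bis(methoxymethoxy)phenyl]propanoic acid | OC(=O)[C@H](Cc1cc(OCOC)c(OCOC)c(Br)c1Br)c1cc(OCOC)c(OC)c(Br)c1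
F7 | step 4 | benzyl 3-[2,3-dibromo-4,5-bis(methoxymethoxy)phenyl]propanoate | O=C(OCc1ccccc1)CCc1cc(OCOC)c(OCOC)c(Br)c1Br
F8 | step 4 | benzyl trimethylsilyl ketene acetal of 3-[2,3-dibromo-4,5-bis(methoxymethoxy)phenyl]propanoic acid | C[Si](C)(C)OC(OCc1ccccc1)=CCc1cc(OCOC)c(OCOC)c(Br)c1Br
F9 | step 8 | (2R)-2-(3-bromo-5-hydroxy-4-methoxyphenyl)-3-(2,3-dibromo-4,5-dihydroxyphenyl)propanoic acid | OC(=O)[C@H](Cc1cc(O)c(O)c(Br)c1Br)c1cc(O)c(OC)c(Br)c1
A1 | direct plan | methyl 2-(3,5-dibromo-4-methoxyphenyl)acetate | COC(=O)Cc1cc(Br)c(OC)c(Br)c1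
A2 | direct plan | 2-(3-bromo-5-hydroxy-4-methoxyphenyl)acetic acid | OC(=O)Cc1cc(O)c(OC)c(Br)c1
A3 | direct plan | 2,3-dibromo-4,5-dihydroxybenzaldehyde | O=Cc1cc(O)c(O)c(Br)c1Br
A4 | direct plan | (2E)-2-(3-acetoxy-5-bromo-4-methoxyphenyl)-3-(4,5-diacetoxy-2,3-dibromophenyl)prop-2-enoic acid | OC(=O)/C(=C/c1cc(OC(C)=O)c(OC(C)=O)c(Br)c1Br)c1cc(OC(C)=O)c(OC)c(Br)c1
A5 | direct plan | rac-2-(3-acetoxy-5-bromo-4-methoxyphenyl)-3-(4,5-diacetoxy-2,3-dibromophenyl)propanoic acid | OC(=O)C(Cc1cc(OC(C)=O)c(OC(C)=O)c(Br)c1Br)c1cc(OC(C)=O)c(OC)c(Br)c1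
A6 | direct plan | 2-(3-acetoxy-5-bromo-4-methoxyphenyl)-3-(4,5-diacetoxy-2,3-dibromophenyl)prop-1-en-1-one | O=C=C(Cc1cc(OC(C)=O)c(OC(C)=O)c(Br)c1Br)c1cc(OC(C)=O)c(OC)c(Br)c1
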